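**Strategy.** Everything rests on cutting ring A twice at neighbouring atoms: the C1'–C(=O) bond and the C2'–O bond. Since C1' (acyl) and C2' (OH) are adjacent and C6' next to C1' also bears oxygen, ring A maps onto an alkoxy-flanked benzyne. In one operation fluoride releases 3,5-bis(methoxymethoxy)benzyne, the carboxylate of the ring B acid adds through oxygen at C2', and the C1' anion captures the acyl group, so the 2'-hydroxy ketone of the dihydrochalcone forms directly and without Lewis acid. The precursors are a phloroglucinol-derived ortho-silylaryl triflate and the MOM-protected 3,5-diprenylphloretic acid; mild methanolysis then frees the phenols.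

Key step: step 7

Remark: primed locants refer to ring A (the acylated phloroglucinol ring), unprimed locants to ring B, and MOM = methoxymethyl; the two positions ortho to the free hydroxyl of compound 2 are equivalent, so silicon at either one leads to the same aryne.

**Step 1**
Reactants: 1 phloroglucinol (benzene-1,3,5-triol)
Product: 2 3,5-bis(methoxymethoxy)phenol
Conditions: MOMCl (2.0 equiv), i-Pr2NEt (2.5 equiv), CH2Cl2/THF, 0 °C to rt
Reagents that add atoms: chloromethyl methyl ether, COCCl
Why: Williamson-type O-alkylation of the phenol with the α-chloro ether is reliable, and limiting the reagent to two equivalents should leave one hydroxyl free, the bis-ether being separated by chromatography from the mono-ether (which can be resubmitted) and the tris-ether.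

**Step 2**
Reactants: 2 3,5-bis(methoxymethoxy)phenol
Product: 3 2-bromo-3,5-bis(methoxymethoxy)phenol
Conditions: NBS (1.0 equiv), CH2Cl2, −78 °C to −20 °C
Reagents that add atoms: N-bromosuccinimide, O=C1CCC(=O)N1Br
Why: Electrophilic aromatic bromination of the strongly activated ring at low temperature should stop at monobromination and favour the two equivalent positions ortho to the free hydroxyl (hydrogen-bonded delivery in a non-polar solvent, C4 being screened by two MOM ethers), which puts bromine between OH and one OMOM.

**Step 3**
Reactants: 3 2-bromo-3,5-bis(methoxymethoxy)phenol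
Product: 6 3,5-bis(methoxymethoxy)-2-(trimethylsilyl)phenyl trifluoromethanesulfonate, via aryl trimethylsilyl ether 4 (not isolated), via lithium 2-silylphenoxide 5 (not isolated)
Conditions: (Me3Si)2NH (1.0 equiv), THF, 65 °C, then concentrate; n-BuLi (1.1 equiv), THF, −78 °C; PhNTf2 (1.2 equiv), −78 °C to rt; neutral work-up
Reagents that add atoms: hexamethyldisilazane, C[Si](C)(C)N[Si](C)(C)C; N-phenylbis(trifluoromethanesulfonimide), O=S(=O)(N(c1ccccc1)S(=O)(=O)C(F)(F)F)C(F)(F)F; n-butyllithium, CCCC[Li] (its lithium is carried only by intermediate 5)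
Why: O-silylation, bromine–lithium exchange and the ensuing 1,3 O-to-C silyl shift (retro-Brook rearrangement) place silicon exactly where bromine was, and the lithium phenoxide is then trapped as the triflate by PhNTf2, a triflyl donor mild enough for the MOM acetals.

**Step 4**
Reactants: 7 methyl 3-(4-hydroxyphenyl)propanoate; 8 prenyl bromide (1-bromo-3-methylbut-2-ene)
Product: 9 methyl 3-[4-hydroxy-3,5-bis(3-methylbut-2-enyl)phenyl]propanoate
Conditions: NaH (2.2 equiv, two portions), 8 (2.2 equiv), toluene, 0 °C to rt
Reagents that add atoms: none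
Why: C-alkylation of a sodium phenoxide with an allylic bromide in a non-polar solvent (tight ion pair shielding oxygen, para position blocked) is a known way to ortho,ortho'-diprenylate para-substituted phenols, and the methyl ester is inert to the phenoxide.

**Step 5**
Reactants: 9 methyl 3-[4-hydroxy-3,5-bis(3-methylbut-2-enyl)phenyl]propanoate
Product: 10 methyl 3-[4-(methoxymethoxy)-3,5-bis(3-methylbut-2-enyl)phenyl]propanoate
Conditions: NaH (1.2 equiv), MOMCl (1.5 equiv), DMF, 0 °C to rt
Reagents that add atoms: chloromethyl methyl ether, COCCl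
Why: Williamson-type MOM protection through the sodium phenoxide in DMF should overcome the hindrance of the two flanking prenyl groups without touching the ester or the alkenes.

**Step 6**
Reactants: 10 methyl 3-[4-(methoxymethoxy)-3,5-bis(3-methylbut-2-enyl)phenyl]propanoate
Product: 11 3-[4-(methoxymethoxy)-3,5-bis(3-methylbut-2-enyl)phenyl]propanoic acid
Conditions: LiOH·H2O (3 equiv), THF/MeOH/H2O, rt; then cold 0.5 M HCl to pH 4–5
Reagents that add atoms: lithium hydroxide, [Li+].[OH-]
Why: Ester saponification at room temperature leaves the MOM acetal and the prenyl alkenes untouched, and acidification only to pH 4–5 in the cold frees the acid without cleaving the acetal.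

**Step 7**
Reactants: 6 3,5-bis(methoxymethoxy)-2-(trimethylsilyl)phenyl trifluoromethanesulfonate; 11 3-[4-(methoxymethoxy)-3,5-bis(3-methylbut-2-enyl)phenyl]propanoic acid
Product: 13 1-[2-hydroxy-4,6-bis(methoxymethoxy)phenyl]-3-[4-(methoxymethoxy)-3,5-bis(3-methylbut-2-enyl)phenyl]propan-1-one, via 3,5-bis(methoxymethoxy)benzyne 12 (not isolated)
Conditions: 6 (1.5 equiv), CsF (4 equiv), THF, 125 °C, sealed vessel
Reagents that add atoms: none
Why: Fluoride attacks silicon of 6 and triflate departs to give aryne 12; the carboxylate oxygen of 11 adds to the aryne carbon remote from the flanking MOM ether (C2'), and the carbanion left on C1' attacks the carbonyl of the ester just formed, passing through a strained four-membered alkoxide that opens to the ortho-acyl phenoxide (an anionic Fries-type 1,3 O-to-C acyl shift). The closest known reaction type is the fluoride-mediated formal insertion of arynes from ortho-silylaryl triflates into the C–O bond of carboxylic acids, which gives ortho-hydroxyaryl ketones. No ring is closed and no stereocentre is formed. The selectivity required is regiochemical, oxygen to C2' and acyl to C1'; it is secured by the C6' alkoxy group beside the triple bond, which directs the nucleophile to the distal carbon and inductively stabilises the C1' carbanion. Hot THF with excess CsF is chosen so that acyl transfer outruns protonation of the carbanion, which would stop at the simple aryl ester. The MOM ethers and the prenyl groups meet neither protic nor Lewis acid.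

**Step 8**
Reactants: 13 1-[2-hydroxy-4,6-bis(methoxymethoxy)phenyl]-3-[4-(methoxymethoxy)-3,5-bis(3-methylbut-2-enyl)phenyl]propan-1-one
Product: 14 4,2',4',6'-tetrahydroxy-3,5-diprenyldihydrochalcone, 3-[4-hydroxy-3,5-bis(3-methylbut-2-enyl)phenyl]-1-(2,4,6-trihydroxyphenyl)propan-1-one
Conditions: HCl (about 0.5 M) in MeOH, rt to 40 °C; NaHCO3 quench
Reagents that add atoms: none
Why: Acid-catalysed acetal exchange with methanol (MOM methanolysis) under dilute, cool conditions should free the three phenols well before the trisubstituted prenyl alkenes are protonated, which avoids chroman formation with the neighbouring C4 hydroxyl.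

**Compound list**
1 | phloroglucinol (benzene-1,3,5-triol) | Oc1cc(O)cc(O)c1 | starting material
2 | 3,5-bis(methoxymethoxy)phenol | COCOc1cc(O)cc(OCOC)c1 | intermediate
3 | 2-bromo-3,5-bis(methoxymethoxy)phenol | COCOc1cc(O)c(Br)c(OCOC)c1 | intermediate
4 | [2-bromo-3,5-bis(methoxymethoxy)phenoxy]trimethylsilane | COCOc1cc(O[Si](C)(C)C)c(Br)c(OCOC)c1 | intermediate
5 | lithium 3,5-bis(methoxymethoxy)-2-(trimethylsilyl)phenoxide | [Li+].[O-]c1cc(OCOC)cc(OCOC)c1[Si](C)(C)C | intermediate
6 | 3,5-bis(methoxymethoxy)-2-(trimethylsilyl)phenyl trifluoromethanesulfonate | COCOc1cc(OCOC)c([Si](C)(C)C)c(OS(=O)(=O)C(F)(F)F)c1 | intermediate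
7 | methyl 3-(4-hydroxyphenyl)propanoate | COC(=O)CCc1ccc(O)cc1 | starting material
8 | prenyl bromide (1-bromo-3-methylbut-2-ene) | CC(C)=CCBr | starting material
9 | methyl 3-[4-hydroxy-3,5-bis(3-methylbut-2-enyl)phenyl]propanoate | COC(=O)CCc1cc(CC=C(C)C)c(O)c(CC=C(C)C)c1 | intermediate
10 | methyl 3-[4-(methoxymethoxy)-3,5-bis(3-methylbut-2-enyl)phenyl]propanoate | COCOc1c(CC=C(C)C)cc(CCC(=O)OC)cc1CC=C(C)C | intermediate
11 | 3-[4-(methoxymethoxy)-3,5-bis(3-methylbut-2-enyl)phenyl]propanoic acid | COCOc1c(CC=C(C)C)cc(CCC(=O)O)cc1CC=C(C)C | intermediate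
12 | 3,5-bis(methoxymethoxy)benzyne | COCOC1=CC#CC(OCOC)=C1 | intermediate
13 | 1-[2-hydroxy-4,6-bis(methoxymethoxy)phenyl]-3-[4-(methoxymethoxy)-3,5-bis(3-methylbut-2-enyl)phenyl]propan-1-one | COCOc1cc(O)c(C(=O)CCc2cc(CC=C(C)C)c(OCOC)c(CC=C(C)C)c2)c(OCOC)c1 | intermediate
14 | 4,2',4',6'-tetrahydroxy-3,5-diprenyldihydrochalcone | CC(C)=CCc1cc(CCC(=O)c2c(O)cc(O)cc2O)cc(CC=C(C)C)c1O | target

**Total step count:** 8. **Longest linear sequence:** 5 steps (1, 2, 3, 7, 8 or 4, 5, 6, 7, 8).

**Steps most likely to fail**

Step 7. The C1' carbanion may be protonated by bifluoride or unreacted acid before the acyl group shifts, so that the reaction stops at the aryl ester. The product phenoxide may also be arylated by excess aryne, and the aryne may be diverted into ene reactions with the prenyl alkenes. The fallback sets out from acid 11 and phloroglucinol 1 and rejoins the route at target 14. Acid 11 would be activated with carbonyldiimidazole and treated with N,O-dimethylhydroxylamine hydrochloride in CH2Cl2 to give the Weinreb amide N-methoxy-N-methyl-3-[4-(methoxymethoxy)-3,5-bis(3-methylbut-2-enyl)phenyl]propanamide F1. Phloroglucinol 1 would be exhaustively protected (NaH, excess MOMCl, DMF) to 1,3,5-tris(methoxymethoxy)benzene F2. n-BuLi in THF at 0 °C should lithiate F2 between two MOM ethers (directed ortho-metalation) to give 2,4,6-tris(methoxymethoxy)phenyllithium F3. Addition of F3 to F1 at −78 °C to 0 °C should stop at the ketone stage through the chelated tetrahedral intermediate and give 3-[4-(methoxymethoxy)-3,5-bis(3-methylbut-2-enyl)phenyl]-1-[2,4,6-tris(methoxymethoxy)phenyl]propan-1-one F4. The methanolysis of step 8 would then remove all four MOM groups and deliver 14.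

Step 4. O-alkylation may compete with C-alkylation, the second ortho alkylation may stay incomplete, and the ester may condense under excess NaH, leaving a mixture that is hard to resolve. The fallback sets out from ester 7 and prenyl bromide 8 and rejoins at MOM ether 10, so that step 5 is not needed. Twofold ortho-bromination of 7 with NBS (2.1 equiv, MeCN) would give methyl 3-(3,5-dibromo-4-hydroxyphenyl)propanoate F5. NaH and MOMCl would convert it into methyl 3-[3,5-dibromo-4-(methoxymethoxy)phenyl]propanoate F6. Zinc insertion into 8 (Zn dust, LiCl, THF) gives (3-methylbut-2-enyl)zinc bromide F7. A twofold Negishi coupling of F6 with F7 (Pd(OAc)2, CPhos, THF, rt), in which the bulky biarylphosphine directs reductive elimination to the unsubstituted allyl terminus, should install both linear prenyl groups and give 10.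

Step 2. Bromination may occur para to the hydroxyl (C4, between the two MOM ethers) or run on to dibromination, eroding the supply of the ortho isomer. The fallback sets out from phenol 2 and rejoins at silyl triflate 6, so that step 3 is not needed. Phenol 2 would be carbamoylated with isopropyl isocyanate (cat. Et3N, CH2Cl2) to 3,5-bis(methoxymethoxy)phenyl N-isopropylcarbamate F8. N-silylation in the flask (TBSOTf, 1.05 equiv, TMEDA, Et2O) would give 3,5-bis(methoxymethoxy)phenyl N-(tert-butyldimethylsilyl)-N-isopropylcarbamate F9. n-BuLi/TMEDA at −78 °C should lithiate the position between the carbamate, the stronger directing group, and one MOM ether (directed ortho-metalation). TMSCl and a mild aqueous work-up would then give 3,5-bis(methoxymethoxy)-2-(trimethylsilyl)phenyl N-isopropylcarbamate F10. Et2NH and DBU in MeCN at 40 °C cleave the carbamate through the isocyanate to 3,5-bis(methoxymethoxy)-2-(trimethylsilyl)phenol F11, which PhNTf2 in the same flask converts into 6.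

**Further compounds**
F1 | step 7 | N-methoxy-N-methyl-3-[4-(methoxymethoxy)-3,5-bis(3-methylbut-2-enyl)phenyl]propanamide | COCOc1c(CC=C(C)C)cc(CCC(=O)N(C)OC)cc1CC=C(C)C
F2 | step 7 | 1,3,5-tris(methoxymethoxy)benzene | COCOc1cc(OCOC)cc(OCOC)c1
F3 | step 7 | 2,4,6-tris(methoxymethoxy)phenyllithium | [Li]c1c(OCOC)cc(OCOC)cc1OCOC
F4 | step 7 | 3-[4-(methoxymethoxy)-3,5-bis(3-methylbut-2-enyl)phenyl]-1-[2,4,6-tris(methoxymethoxy)phenyl]propan-1-one | COCOc1cc(OCOC)c(C(=O)CCc2cc(CC=C(C)C)c(OCOC)c(CC=C(C)C)c2)c(OCOC)c1
F5 | step 4 | methyl 3-(3,5-dibromo-4-hydroxyphenyl)propanoate | COC(=O)CCc1cc(Br)c(O)c(Br)c1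
F6 | step 4 | methyl 3-[3,5-dibromo-4-(methoxymethoxy)phenyl]propanoate | COCOc1c(Br)cc(CCC(=O)OC)cc1Br
F7 | step 4 | (3-methylbut-2-enyl)zinc bromide | CC(C)=CC[Zn]Br
F8 | step 2 | 3,5-bis(methoxymethoxy)phenyl N-isopropylcarbamate | COCOc1cc(OCOC)cc(OC(=O)NC(C)C)c1
F9 | step 2 | 3,5-bis(methoxymethoxy)phenyl N-(tert-butyldimethylsilyl)-N-isopropylcarbamate | COCOc1cc(OCOC)cc(OC(=O)N(C(C)C)[Si](C)(C)C(C)(C)C)c1
F10 | step 2 | 3,5-bis(methoxymethoxy)-2-(trimethylsilyl)phenyl N-isopropylcarbamate | COCOc1cc(OCOC)c([Si](C)(C)C)c(OC(=O)NC(C)C)c1
F11 | step 2 | 3,5-bis(methoxymethoxy)-2-(trimethylsilyl)phenol | COCOc1cc(O)c([Si](C)(C)C)c(OCOC)c1
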